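**Retrosynthetic overview**

1. Stereocentre: C2 of each dihydrobenzofuran is the carbinol carbon of the L‑glutamic‑acid‑derived lactone acid 1. Its CO2H is turned into the isopropenyl group (via acid chloride 2 and ketone 3 to lactone 4), so the oxygen ring is bought, not made.
2. Key disconnection: silyl ketene acetal 5 (from 4) plus methyl 3‑bromocoumalate 6 give, via adduct 7 and diene 8, aryl bromide 9. The benzene ring is cut at C3a–C4 and C7–C7a (Diels–Alder, then loss of CO2 and silanol).
3. Biaryl bond C7–C7′: diester 10 is cut into two molecules of 9 (nickel‑catalysed reductive homocoupling).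
4. Last: the two acids of target 11 come from the methyl esters of 10.
5. Ring order: oxygen ring (from the lactone) → benzene ring (cycloaddition) → biaryl bond.

Assumption: 1 and 6 are taken as catalogue compounds (1 is made from L‑glutamic acid with retention; 6 is methyl 3‑bromocoumalate).

**Step 1**
Reactants: 1 (S)-5-oxotetrahydrofuran-2-carboxylic acid
Product: 3 (S)-5-acetyldihydrofuran-2(3H)-one, via acid chloride 2 (not isolated)
Conditions: (COCl)2, cat. DMF, CH2Cl2, 0 → 23 °C; evaporate; then MeMgBr (1.05 equiv, slow addition), Fe(acac)3 (3 mol %), THF, −78 °C; cold aq. NH4Cl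
Reagents that add atoms: methylmagnesium bromide, C[Mg]Br (the methyl group of 3); oxalyl chloride, O=C(Cl)C(=O)Cl (the chlorine of intermediate 2 only)
Why: Acid chloride formation followed by iron‑catalysed Kumada‑type acylation consumes the acyl chloride at −78 °C faster than MeMgBr attacks the lactone or the new ketone, and the bought stereocentre is carried through unchanged.

**Step 2**
Reactants: 3 (S)-5-acetyldihydrofuran-2(3H)-one
Product: 4 (S)-5-(prop-1-en-2-yl)dihydrofuran-2(3H)-one
Conditions: Zn, CH2Br2, TiCl4, THF, −40 → 5 °C (reagent pre‑formed); then 3, CH2Cl2, 0 → 23 °C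
Reagents that add atoms: dibromomethane, BrCBr
Why: Lombardo methylenation olefinates the ketone but not the lactone and is non‑basic, so the enolisable α‑acyloxy stereocentre keeps its configuration.

**Step 3**
Reactants: 4 (S)-5-(prop-1-en-2-yl)dihydrofuran-2(3H)-one
Product: 5 trimethyl{[(5S)-5-(prop-1-en-2-yl)-4,5-dihydrofuran-2-yl]oxy}silane
Conditions: LiN(iPr)2 (commercial solution, 1.1 equiv), Me3SiCl (1.3 equiv, in situ quench), THF, −78 °C; evaporate, pentane, filter under N2 (no aqueous work‑up), use crude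
Reagents that add atoms: chlorotrimethylsilane, C[Si](C)(C)Cl
Why: Kinetic enolisation at the only α‑CH2 of the lactone with O‑silylation gives the cyclic silyl ketene acetal; C5–H is not acidic, so the stereocentre is untouched.

**Step 4**
Reactants: 5 trimethyl{[(5S)-5-(prop-1-en-2-yl)-4,5-dihydrofuran-2-yl]oxy}silane (1.3 equiv); 6 methyl 3-bromo-2-oxo-2H-pyran-5-carboxylate
Product: 9 methyl (2S)-7-bromo-2-(prop-1-en-2-yl)-2,3-dihydro-1-benzofuran-5-carboxylate, via bridged lactone adduct 7 (not isolated), via silyloxy cyclohexadiene 8 (not isolated)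
Conditions: PhMe, 60 → 100 °C, 12 h (N2, strictly dry); then DBU (0.2 equiv), 23 °C
Reagents that add atoms: none
Why: Inverse‑electron‑demand Diels–Alder reaction (2‑pyrone benzannulation) joins the nucleophilic ketene‑acetal carbon to C6 of the pyrone and the acetal carbon to C3; retro‑Diels–Alder loss of CO2 and β‑elimination of the exocyclic silanol then aromatise the ring, placing O para to the ester and Br ortho to O, with the stereocentre a spectator.

**Step 5**
Reactants: 9 methyl (2S)-7-bromo-2-(prop-1-en-2-yl)-2,3-dihydro-1-benzofuran-5-carboxylate (two molecules)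
Product: 10 dimethyl (2S,2′S)-2,2′-di(prop-1-en-2-yl)-2,2′,3,3′-tetrahydro-[7,7′-bi-1-benzofuran]-5,5′-dicarboxylate
Conditions: NiCl2(PPh3)2 (10 mol %), PPh3 (20 mol %), Zn dust (1.5 equiv), Et4NI (1.0 equiv), THF, 50 °C
Reagents that add atoms: none
Why: Nickel‑catalysed reductive (Ullmann‑type) homocoupling: zerovalent nickel made by Zn inserts into the C–Br bond and two aryl groups are joined, while esters, alkenes and the remote stereocentres are inert and the di‑ortho‑oxygenated axis is not a stable stereo‑element.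

**Step 6**
Reactants: 10 dimethyl (2S,2′S)-2,2′-di(prop-1-en-2-yl)-2,2′,3,3′-tetrahydro-[7,7′-bi-1-benzofuran]-5,5′-dicarboxylate
Product: 11 eurycomalin A, (2S,2′S)-2,2′-di(prop-1-en-2-yl)-2,2′,3,3′-tetrahydro-[7,7′-bi-1-benzofuran]-5,5′-dicarboxylic acid
Conditions: LiOH·H2O (6 equiv), THF/MeOH/H2O 3:1:1, 40 °C; then 1 M HCl to pH 2
Reagents that add atoms: lithium hydroxide, [Li+].[OH-] (one oxygen of each CO2H)
Why: Saponification (BAc2) of both aryl methyl esters; the stereocentres are not α to a carbonyl and the isopropenyl groups are base‑stable.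

**Compound list**

1 | (S)-5-oxotetrahydrofuran-2-carboxylic acid | OC(=O)[C@@H]1CCC(=O)O1 | starting material
2 | (S)-5-oxotetrahydrofuran-2-carbonyl chloride (not isolated) | ClC(=O)[C@@H]1CCC(=O)O1 | intermediate
3 | (S)-5-acetyldihydrofuran-2(3H)-one | CC(=O)[C@@H]1CCC(=O)O1 | intermediate
4 | (S)-5-(prop-1-en-2-yl)dihydrofuran-2(3H)-one | C=C(C)[C@@H]1CCC(=O)O1 | intermediate
5 | trimethyl{[(5S)-5-(prop-1-en-2-yl)-4,5-dihydrofuran-2-yl]oxy}silane | C=C(C)[C@@H]1CC=C(O[Si](C)(C)C)O1 | intermediate
6 | methyl 3-bromo-2-oxo-2H-pyran-5-carboxylate (methyl 3-bromocoumalate) | COC(=O)C1=COC(=O)C(Br)=C1 | starting material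
7 | Diels–Alder adduct (not isolated): 2-oxabicyclo[2.2.2]oct-5-en-3-one with Br on the bridgehead next to C=O, CO2Me on the alkene, and the (S)-2-isopropenyl-tetrahydrofuran ring fused across the two new sp3 carbons, OSiMe3 on the ketal carbon; diastereomer mixture at the new sp3 centres | O=C1OC2C(C(=O)OC)=CC1(Br)C1(O[Si](C)(C)C)O[C@H](C(C)=C)CC21 | intermediate
8 | methyl (2S)-7-bromo-2-(prop-1-en-2-yl)-7a-(trimethylsilyloxy)-2,3,3a,7a-tetrahydro-1-benzofuran-5-carboxylate (not isolated; 3a/7a mixture) | COC(=O)C1=CC2C[C@@H](C(C)=C)OC2(O[Si](C)(C)C)C(Br)=C1 | intermediate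
9 | methyl (2S)-7-bromo-2-(prop-1-en-2-yl)-2,3-dihydro-1-benzofuran-5-carboxylate | C=C(C)[C@@H]1Cc2cc(C(=O)OC)cc(Br)c2O1 | intermediate
10 | dimethyl (2S,2′S)-2,2′-di(prop-1-en-2-yl)-2,2′,3,3′-tetrahydro-[7,7′-bi-1-benzofuran]-5,5′-dicarboxylate | C=C(C)[C@@H]1Cc2cc(C(=O)OC)cc(-c3cc(C(=O)OC)cc4c3O[C@H](C(=C)C)C4)c2O1 | intermediate
11 | eurycomalin A | C=C(C)[C@@H]1Cc2cc(C(=O)O)cc(-c3cc(C(=O)O)cc4c3O[C@H](C(=C)C)C4)c2O1 | target

**Step count**

Total steps: 6. Longest linear sequence: 6 (1 → 3 → 4 → 5 → 9 → 10 → 11).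

**Steps most likely to fail, with fallbacks**

Step 4 (cycloaddition cascade) is the main risk. I know of no direct precedent for a cyclic silyl ketene acetal in this pyrone benzannulation; the step rests on analogy with acyclic ketene acetals. Three things can go wrong:
- The first C–C bond may be followed by silyl transfer, giving a Michael adduct instead of ring closure.
- Acetal 5 is an allyl silyl ketene acetal and on prolonged heating could undergo an Ireland–Claisen shift to a cyclopentene carboxylate. This needs a strained norbornane‑like boat, which is why the reaction is started at 60 °C.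
- Water would open ketal 8 to a phenol.

The fallback sets out from 3 and comes back at 9, postponing the alkene so that the dienophile holds no allylic C–O bond. Ketone 3 is methylated with MeTi(OiPr)3 (THF, −20 → 23 °C; adds to ketones but not lactones, non‑basic) to the tertiary alcohol (S)-5-(2-hydroxypropan-2-yl)dihydrofuran-2(3H)-one F1. LiN(iPr)2 (2.2 equiv) and Me3SiCl give the doubly silylated ketene acetal trimethyl{[(5S)-5-(2-(trimethylsilyloxy)propan-2-yl)-4,5-dihydrofuran-2-yl]oxy}silane F2. Heating F2 with 6 in PhMe runs the same cycloaddition through the bridged lactone adduct F3 and the silyloxy cyclohexadiene F4 to the aryl bromide silyl ether methyl (2S)-7-bromo-2-(2-(trimethylsilyloxy)propan-2-yl)-2,3-dihydro-1-benzofuran-5-carboxylate F5. Dilute HCl in THF frees the alcohol methyl (2S)-7-bromo-2-(2-hydroxypropan-2-yl)-2,3-dihydro-1-benzofuran-5-carboxylate F6. Dehydration with the Burgess reagent (MeO2CN–SO2NEt3 inner salt, PhMe, 60 °C) then gives 9. The price is two more steps and the regiochemistry of the dehydration.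

Step 5 (homocoupling) may give hydrodebromination or nickel‑hydride isomerisation of the isopropenyl group. The fallback sets out from 9 and comes back at 10. Miyaura borylation (B2pin2, Pd(dppf)Cl2, KOAc, dioxane, 80 °C) gives the boronate methyl (2S)-2-(prop-1-en-2-yl)-7-(4,4,5,5-tetramethyl-1,3,2-dioxaborolan-2-yl)-2,3-dihydro-1-benzofuran-5-carboxylate F7. Suzuki–Miyaura coupling of F7 with a second equivalent of 9 (Pd(OAc)2, SPhos, K3PO4, PhMe/H2O, 80 °C) gives 10.

Step 2 (Lombardo methylenation) may suffer from low conversion, loss of the volatile product, or partial racemisation of the α‑acyloxy ketone. The fallback sets out from 3 and comes back at 4 as a two‑stage Peterson olefination. Me3SiCH2MgCl with CeCl3 (THF, −78 °C; low basicity, ketone‑selective) gives the β‑hydroxysilane (5S)-5-[2-hydroxy-1-(trimethylsilyl)propan-2-yl]dihydrofuran-2(3H)-one F8 as a carbinol epimer mixture. Acid‑induced elimination (cat. H2SO4, THF, 23 °C) then gives 4 regiospecifically.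

**Further compounds**

F1 | step 4 | (S)-5-(2-hydroxypropan-2-yl)dihydrofuran-2(3H)-one | CC(C)(O)[C@@H]1CCC(=O)O1
F2 | step 4 | trimethyl{[(5S)-5-(2-(trimethylsilyloxy)propan-2-yl)-4,5-dihydrofuran-2-yl]oxy}silane | C[Si](C)(C)OC(C)(C)[C@@H]1CC=C(O[Si](C)(C)C)O1
F3 | step 4 | bridged lactone adduct of F2 and 6 (diastereomer mixture at the new sp3 centres) | O=C1OC2C(C(=O)OC)=CC1(Br)C1(O[Si](C)(C)C)O[C@H](C(C)(C)O[Si](C)(C)C)CC21
F4 | step 4 | methyl (2S)-7-bromo-7a-(trimethylsilyloxy)-2-(2-(trimethylsilyloxy)propan-2-yl)-2,3,3a,7a-tetrahydro-1-benzofuran-5-carboxylate | COC(=O)C1=CC2C[C@@H](C(C)(C)O[Si](C)(C)C)OC2(O[Si](C)(C)C)C(Br)=C1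
F5 | step 4 | methyl (2S)-7-bromo-2-(2-(trimethylsilyloxy)propan-2-yl)-2,3-dihydro-1-benzofuran-5-carboxylate | C[Si](C)(C)OC(C)(C)[C@@H]1Cc2cc(C(=O)OC)cc(Br)c2O1
F6 | step 4 | methyl (2S)-7-bromo-2-(2-hydroxypropan-2-yl)-2,3-dihydro-1-benzofuran-5-carboxylate | CC(C)(O)[C@@H]1Cc2cc(C(=O)OC)cc(Br)c2O1
F7 | step 5 | methyl (2S)-2-(prop-1-en-2-yl)-7-(4,4,5,5-tetramethyl-1,3,2-dioxaborolan-2-yl)-2,3-dihydro-1-benzofuran-5-carboxylate | C=C(C)[C@@H]1Cc2cc(C(=O)OC)cc(B3OC(C)(C)C(C)(C)O3)c2O1
F8 | step 2 | (5S)-5-[2-hydroxy-1-(trimethylsilyl)propan-2-yl]dihydrofuran-2(3H)-one | C[Si](C)(C)CC(C)(O)[C@@H]1CCC(=O)O1
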